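**Assumption:** the target has no stereocentre and no stereogenic double bond, so it is achiral and needs no enantiocontrol; it is made as the 2-hydroxy-1,4-quinone tautomer drawn (C21 n-alkyl chain).

## Retrosynthetic overview

1. Target ⇐ 2-heneicosyl-6-methoxy-1,4-benzoquinone (C–O bond at the last ring CH next to the chain, then re-oxidation) ⇐ 3-heneicosyl-5-methoxyphenol (para-oxygenation). These are the two post-PKS hydroxylations of an O-methylated alkylresorcinol.
2. 3-Heneicosyl-5-methoxyphenol ⇐ a tetraketide acid by C2→C7 aldol, dehydration and loss of CO2 (the alkylresorcinol-synthase ring closure), run on a chain whose C3 oxygen already carries the methyl group.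
3. Tetraketide acid ⇐ tetraketide pyranone (hydroxide ring opening) ⇐ Claisen union of the triketide 4-methoxy-6-methyl-2-pyranone with the fatty-acyl starter methyl docosanoate.
4. Ring order: the carbocycle is the only ring of the target and is formed in step 2; the pyranone ring is only a mask, opened in the same flask.

## Route

**Step 1**
Reactants: 1 4-methoxy-6-methyl-2H-pyran-2-one (2.1 equiv); 2 methyl docosanoate (1.0 equiv)
Product: 3 4-methoxy-6-(2-oxotricosyl)-2H-pyran-2-one
Conditions: LDA (2.1 equiv, commercial solution), THF, −78 °C; then 2 in THF, −78 → 0 °C; aq. HCl work-up (excess 1 recovered)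
Reagents that add atoms: none
Why: Claisen-type C-acylation, in which LDA removes the vinylogously acidic 6-methyl proton of 1 and the extended enolate attacks the ester carbonyl of 2 through its exocyclic carbon, while the second equivalent of anion deprotonates the more acidic ketone 3 as it forms, which drives the condensation and prevents over-addition.

**Step 2**
Reactants: 3 4-methoxy-6-(2-oxotricosyl)-2H-pyran-2-one
Product: 6 3-heneicosyl-5-methoxyphenol, via ring-opened tetraketide acid 4 (not isolated), via O-methylresorcylic acid 5 (not isolated)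
Conditions: 2 M aq. KOH (10 equiv), 1,4-dioxane, 60 °C, Ar; then conc. HCl to pH 1, reflux
Reagents that add atoms: none
Why: Proposed new method: hydroxide opens the lactone at C2 to the tetraketide carboxylate 4 whose C3 carbonyl stays locked as the methyl enol ether, the dienolate formed by γ-deprotonation at C4 can only close through C2 onto the C7 ketone because a carboxylate cannot act as a Claisen acceptor, dehydration and tautomerisation give acid 5, and its carboxyl (para to OH, flanked by OMe and the chain) is lost by ipso-protonation in hot acid; the closest known reaction type is the aqueous-KOH recyclisation of 4-hydroxy-6-(2-oxoalkyl)-2-pyranones to 6-substituted β-resorcylic acids (polyketide-type aldol) followed by their thermal decarboxylation to 5-substituted resorcinols; no stereocentre is formed.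

**Step 3**
Reactants: 6 3-heneicosyl-5-methoxyphenol
Product: 7 2-heneicosyl-6-methoxy-1,4-benzoquinone
Conditions: (KO3S)2NO (2.5 equiv), aq. KH2PO4, Aliquat 336 (cat.), CH2Cl2/H2O, rt
Reagents that add atoms: Fremy's salt (dipotassium nitrosodisulfonate), [K+].[K+].[O-]S(=O)(=O)N([O])S(=O)(=O)[O-]
Why: Teuber oxidation, in which the nitroxyl radical abstracts the phenolic hydrogen, a second equivalent couples at the free para carbon (between OMe and the chain) and loss of imidodisulfonate gives the para-quinone, as is standard for 3-alkyl-5-methoxyphenols.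

**Step 4**
Reactants: 7 2-heneicosyl-6-methoxy-1,4-benzoquinone
Product: 10 2-heneicosyl-3-hydroxy-5-methoxy-1,4-benzoquinone, via triacetate 8 (not isolated), via benzenetriol 9 (not isolated)
Conditions: Ac2O (6 equiv), conc. H2SO4 (cat.), CH2Cl2, rt; then MeOH, conc. HCl (cat.), reflux, N2; then aq. FeCl3 (2.2 equiv), rt
Reagents that add atoms: acetic anhydride, CC(=O)OC(C)=O
Why: Thiele–Winter acetoxylation followed by deacetylation and oxidation, in which acetate adds to the acid-activated quinone at the only ring CH that is β to the non-vinylogous carbonyl (the other CH is the electron-rich α-carbon of the methoxy enone) to give 8 with the new oxygen next to the chain, acid methanolysis frees triol 9 under N2, and FeCl3 oxidises its 1,4-dihydroxy pair to the quinone while the hydroxyl beside the chain remains.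

## Compound list

1 | 4-methoxy-6-methyl-2H-pyran-2-one | COC1=CC(=O)OC(C)=C1 | starting material
2 | methyl docosanoate (methyl behenate) | CCCCCCCCCCCCCCCCCCCCCC(=O)OC | starting material
3 | 4-methoxy-6-(2-oxotricosyl)-2H-pyran-2-one | CCCCCCCCCCCCCCCCCCCCCC(=O)CC1=CC(OC)=CC(=O)O1 | intermediate
4 | (2E)-3-methoxy-5,7-dioxooctacos-2-enoic acid (present as potassium salt) | CCCCCCCCCCCCCCCCCCCCCC(=O)CC(=O)C\C(OC)=C/C(O)=O | intermediate
5 | 2-heneicosyl-4-hydroxy-6-methoxybenzoic acid | CCCCCCCCCCCCCCCCCCCCCc1cc(O)cc(OC)c1C(O)=O | intermediate
6 | 3-heneicosyl-5-methoxyphenol | CCCCCCCCCCCCCCCCCCCCCc1cc(O)cc(OC)c1 | intermediate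
7 | 2-heneicosyl-6-methoxycyclohexa-2,5-diene-1,4-dione | CCCCCCCCCCCCCCCCCCCCCC1=CC(=O)C=C(OC)C1=O | intermediate
8 | 3-heneicosyl-5-methoxybenzene-1,2,4-triyl triacetate | CCCCCCCCCCCCCCCCCCCCCc1c(OC(C)=O)c(OC(C)=O)cc(OC)c1OC(C)=O | intermediate
9 | 3-heneicosyl-5-methoxybenzene-1,2,4-triol | CCCCCCCCCCCCCCCCCCCCCc1c(O)c(O)cc(OC)c1O | intermediate
10 | 2-heneicosyl-3-hydroxy-5-methoxycyclohexa-2,5-diene-1,4-dione (CNP0317656.0) | CCCCCCCCCCCCCCCCCCCCCC1=C(O)C(=O)C=C(OC)C1=O | target

## Step count and risks

Total steps: 4. Longest linear sequence: 4.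

**Steps most likely to fail**

Step 2 (highest risk). The enolised pyranone may open slowly, the enol-ether methyl may be lost, or a γ-pyranone may form. The fallback sets out from 2 and comes back at 6, and it moves the O-methylation to after ring formation. The dianion of commercial triacetic acid lactone (4-hydroxy-6-methyl-2H-pyran-2-one, CC1=CC(O)=CC(=O)O1; LDA 3 equiv, THF, 0 °C) is acylated with 2 to give 4-hydroxy-6-(2-oxotricosyl)-2H-pyran-2-one F3. Aqueous KOH converts this by the known recyclisation into 2-heneicosyl-4,6-dihydroxybenzoic acid F4. Heating the acidified solution removes CO2 and gives 5-heneicosylbenzene-1,3-diol F5. Mono-O-methylation (Me2SO4 1.0 equiv, K2CO3, acetone; the two hydroxyls are equivalent, unreacted diol recycled) then gives 6.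

Step 1. The stabilised pyranone anion may react sluggishly with the unactivated, poorly soluble ester, or be quenched by the product. The fallback sets out from 1 and 2 and comes back at 3, and it replaces the Claisen acylation by aldol addition plus oxidation. Ester 2 is reduced with DIBAL-H (toluene, −78 °C) to docosanal F1. The lithium anion of 1 (LDA 1.1 equiv, THF, −78 °C) adds to it to give rac-6-(2-hydroxytricosyl)-4-methoxy-2H-pyran-2-one F2; the carbinol is racemic and its stereocentre disappears in the next operation. Dess–Martin periodinane (NaHCO3, CH2Cl2, rt) oxidises it to 3.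

Step 4. Acetoxylation of the hindered 2,6-disubstituted quinone may be slow or unselective, and the telescoped hydrolysis may cause partial O-methylation. The fallback sets out from 7 and comes back at 10, and it replaces acetoxylation and redox cycling by nucleophilic epoxidation and isomerisation. H2O2/Na2CO3 (aq. dioxane, 0 °C) epoxidises the electron-poor alkyl-substituted double bond (the methoxy-substituted one is a deactivated vinylogous ester) to give rac-1-heneicosyl-3-methoxy-7-oxabicyclo[4.1.0]hept-3-ene-2,5-dione F6 (cis-fused, one enantiomer drawn). Brief treatment with conc. H2SO4 at 0 °C (or Et3N in CH2Cl2) removes the epoxide C–H α to the carbonyl and opens the ring directly to the hydroxyquinone 10.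

## Further compounds

F1 | step 1 | docosanal | CCCCCCCCCCCCCCCCCCCCCC=O
F2 | step 1 | rac-6-(2-hydroxytricosyl)-4-methoxy-2H-pyran-2-one | CCCCCCCCCCCCCCCCCCCCCC(O)CC1=CC(OC)=CC(=O)O1
F3 | step 2 | 4-hydroxy-6-(2-oxotricosyl)-2H-pyran-2-one | CCCCCCCCCCCCCCCCCCCCCC(=O)CC1=CC(O)=CC(=O)O1
F4 | step 2 | 2-heneicosyl-4,6-dihydroxybenzoic acid | CCCCCCCCCCCCCCCCCCCCCc1cc(O)cc(O)c1C(O)=O
F5 | step 2 | 5-heneicosylbenzene-1,3-diol | CCCCCCCCCCCCCCCCCCCCCc1cc(O)cc(O)c1
F6 | step 4 | rac-1-heneicosyl-3-methoxy-7-oxabicyclo[4.1.0]hept-3-ene-2,5-dione | CCCCCCCCCCCCCCCCCCCCC[C@]12O[C@H]1C(=O)C=C(OC)C2=O
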